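Two questions stand on this flask: how much target it holds at the end, and how near its dissolved gas stands to saturation.

| setting | east | south-west | flask |
|---|---|---|---|
| substrate | 0.25 M | 0.40 M | 0.18 M |
| gas phase | 14 mM (held) | 14 mM (held) | 14 mM (held) |
| remark | run made earlier | run made earlier |  |
| time |  |  | 6.0 h |

| east: time / h | east: target / % | south-west: time / h | south-west: target / % |
|---|---|---|---|
| 0.500 | 5 | 1.50 | 10 |
| 1.00 | 6 | 3.00 | 10 |
| 2.50 | 14 | 5.00 | 15 |
| 6.00 | 18 | 6.00 | 17 |

(each reading ± 1.5 percentage points)

- in percentages every species weighs as the substrate in it: one side product counts as two
- at the start none of the gas is dissolved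
- on the list of suspects stand: gas phase <-> dissolved gas; substrate + dissolved gas -> target; dissolved gas + target -> over-reacted product; substrate + target -> side product

- target at 6.0 h, in percent of the substrate charged
- concentration of dissolved gas in solution at 6.0 h, in percent of saturation

Before any rate constant, ask whether the early rate follows the charge. With dissolved gas near saturation, the step that joins substrate and dissolved gas into target runs in proportion to the substrate present, so early target should follow the charge. So take the first reading of each run, at 0.500 h in the east run and 1.50 h in the south-west run, as target made per hour: the east run gives 25.0 mM h⁻¹ and the south-west run 26.7 mM h⁻¹. The charge rose by a factor of 1.60, but the rate by less than that, a factor of 1.07, though scatter weighs heavily on such small readings.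

I therefore read gas transfer as the rate-limiting step, with a supply G of about 25.8 mM h⁻¹, the mean of the two, much the same at both charges. What you carry forward is the gas equivalents E: G times the time, divided by the substrate charged, which is moles of gas delivered per mole of substrate. Target takes one gas and over-reacted product two, so this flask, with E = 0.861, falls short of the 2 needed to over-react its whole charge. My reckoning is that gas is used about as it arrives and stays well below saturation. For target I have nothing sharper than the 17% to 18% read at 6.00 h in the runs.

The forecast gives 19% target (16% to 22%) and 85% of saturation (60% to 97%), with “dissolved gas fairly near saturation”. On the gas, my reckoning parts from it.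

The flask gives 18.9% target and 15.5% of saturation, far less than forecast.

    gas phase ⇌ dissolved gas, rate k1*(csat - [dissolved gas]) (kL = 6.80 × 10⁻⁴ s⁻¹)
    substrate + dissolved gas → target (k = 0.0270 M⁻¹ s⁻¹)
    dissolved gas + target → over-reacted product (k = 0.0590 M⁻¹ s⁻¹)
    substrate + target → side product (k = 1.20 × 10⁻⁴ M⁻¹ s⁻¹)

At the end this flask's products hold 0.991 gas per substrate charged, against E = 0.861. A neighbouring flask, the same but charged with 0.072 M of substrate, has E = 2.15, above the 2 that full over-reaction takes. So you expect over-reacted product to stand above target in that flask, and at 6.00 h it holds 85.9% over-reacted product against 5.16% target, with 6.38% substrate left. Its products hold 1.78 gas per substrate charged, and its dissolved gas stands at 0.00868 M.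

The earlier runs and the new flask were computed for an exercise, noise included.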